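**Plan**

1. Retrosynthesis (azulene numbering; C1′ is the CH bearing CH2OAc, C2′ the lactone C3): cut C8=CH2 (ketone methylenation), the acetate and lactone C–O bonds, C2′–CH2CO2 (enolate alkylation), C1′–CH2O carbon (vinyl conjugate addition) and C1′=C2′ (olefination), back to a 1-formyl-1-methylhydroazulen-2-one.
2. Enabling feature: cyclopentane carbon C1 carries CH3 and C1′ and lies between ring-fusion C8a and C2. This is the pattern left by a 1,2-acyl shift in a β-methyl α,β-epoxycyclohexanone, so the C1–C2 ring bond is cut and C1′ is the expelled epoxide CH (formyl).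
3. The epoxy ketone goes back to a cis-fused cyclohexenone (two ring bonds, Diels–Alder of 4,4-dimethylcyclohept-2-enone with a 2-silyloxypenta-1,3-diene). The cycloheptenone comes from 3-methylcyclohexenone by ring expansion.
4. Forward order: seven-membered ring, then six-membered ring by cycloaddition, then six-to-five contraction, then the side chain built carbon by carbon on the formyl group; C2 is deoxygenated on the way and C8 methylenated last.
5. Stereochemistry: C3a/C8a from the catalyst-controlled cis cycloaddition; C1 from convex-face epoxidation and inversion in the acyl shift; C1′ and C2′ from one (R)-4-benzyloxazolidinone (conjugate addition, then enolate alkylation).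

Key step: step 11

Remarks
- Numbering: the benzo[7]annulene intermediates (step 5 to step 11 precursor) use C2 (enol ether/ketone), C3, C4 (methyl-bearing), C4a/C9a (ring fusion), C5 (cycloheptanone or ketal carbon), C9 (CMe2). The hydroazulenes use C1 (quaternary), C2, C3, C3a/C8a (ring fusion), C4 (CMe2), C8.
- Assumption: the (S)-configured oxazaborolidinium catalyst is taken to bind the cycloheptenone in the usual α-C–H···O mode and to expose the enone face that leads to the adduct drawn; if the sense were opposite, the (R)-catalyst would be used with no other change.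
- The cyclopropane and the chloro ketone of steps 2–3 are racemic; their stereocentres are erased in step 3.

**Route**

Step 1
Reactants: 1 3-methylcyclohex-2-en-1-one
Product: 2 3,3-dimethyl-1-(trimethylsilyloxy)cyclohex-1-ene
Conditions: MeMgBr, CuBr·SMe2 (5 mol%), TMSCl, DMPU, THF, −78 → −40 °C; Et3N
Reagents that add atoms: methylmagnesium bromide C[Mg]Br; chlorotrimethylsilane C[Si](C)(C)Cl
Why: Copper-catalysed 1,4-addition of methyl to the β-methyl enone and O-silylation of the resulting enolate without equilibration fix the enol ether double bond on the side of the new quaternary carbon (conjugate addition–enolate trapping).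

Step 2
Reactants: 2 3,3-dimethyl-1-(trimethylsilyloxy)cyclohex-1-ene
Product: 3 (±)-5,5-dimethyl-1-(trimethylsilyloxy)bicyclo[4.1.0]heptane
Conditions: Et2Zn, CH2I2, toluene, 0 °C → rt
Reagents that add atoms: diiodomethane ICI
Why: Simmons–Smith cyclopropanation (diethylzinc variant) of the electron-rich silyl enol ether; the cis ring fusion is forced and the racemic centres are removed in step 3.

Step 3
Reactants: 3 (±)-5,5-dimethyl-1-(trimethylsilyloxy)bicyclo[4.1.0]heptane
Product: 5 4,4-dimethylcyclohept-2-en-1-one, via 3-chloro-4,4-dimethylcycloheptanone 4 (not isolated)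
Conditions: FeCl3, DMF, 0 °C → rt; then NaOAc, MeOH, reflux
Reagents that add atoms: none
Why: One-electron oxidation of the siloxycyclopropane by iron(III) cleaves the internal ring bond to the secondary β-keto radical, chlorine transfer gives the β-chloro ketone and acetate-induced E1cB elimination gives the ring-expanded enone with the gem-dimethyl group at C4 (oxidative ring expansion of siloxycyclopropanes).

Step 4
Reactants: 6 (E)-pent-3-en-2-one
Product: 7 (E)-2-(triisopropylsilyloxy)penta-1,3-diene
Conditions: LDA, THF, −78 °C; TIPSOTf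
Reagents that add atoms: triisopropylsilyl trifluoromethanesulfonate CC(C)[Si](C(C)C)(C(C)C)OS(=O)(=O)C(F)(F)F
Why: Kinetic deprotonation at the acetyl methyl group and O-silylation give the cross-conjugated 2-silyloxydiene and leave the E-propenyl unit untouched.

Step 5
Reactants: 5 4,4-dimethylcyclohept-2-en-1-one; 7 (E)-2-(triisopropylsilyloxy)penta-1,3-diene
Product: 8 cis-fused 4,9,9-trimethyl-2-(triisopropylsilyloxy)-1,4,4a,6,7,8,9,9a-octahydro-5H-benzo[7]annulen-5-one (endo adduct, 4-H cis to 4a-H)
Conditions: (S)-B-(o-tolyl)-diphenylprolinol oxazaborolidine·Tf2NH (20 mol%), CH2Cl2, −78 → −20 °C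
Reagents that add atoms: none
Why: Lewis-acid-catalysed Diels–Alder reaction in which the 2-silyloxy and 4-methyl groups both direct the diene CH2 terminus to the enone β-carbon, suprafacial addition fixes the cis ring fusion, and the cationic oxazaborolidine shields one enone face to set the absolute configuration at C4a/C9a (the C4 centre is erased in step 6).

Step 6
Reactants: 8 Diels–Alder adduct (silyl enol ether)
Product: 9 cis-4,9,9-trimethyl-4a,6,7,8,9,9a-hexahydro-1H-benzo[7]annulene-2,5-dione (C3=C4 enone)
Conditions: Pd(OAc)2 (1.1 equiv), MeCN, rt → 40 °C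
Reagents that add atoms: none
Why: Saegusa–Ito oxidation, in which the palladium enolate formed regiospecifically from the silyl enol ether loses the C4 hydride and gives the β-methyl enone without touching the ring-fusion centres.

Step 7
Reactants: 9 enedione
Product: 10 cis-5,5-(ethane-1,2-diyldioxy)-4,9,9-trimethyl-1,4a,5,6,7,8,9,9a-octahydro-2H-benzo[7]annulen-2-one
Conditions: TMSOCH2CH2OTMS, TMSOTf (5 mol%), CH2Cl2, −78 → −20 °C; pyridine quench
Reagents that add atoms: 1,2-bis(trimethylsilyloxy)ethane C[Si](C)(C)OCCO[Si](C)(C)C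
Why: Aprotic silyl-triflate-catalysed dioxolane formation is selective for the saturated cycloheptanone over the less electrophilic conjugated ketone, and the low temperature protects the acidic C4a–H.

Step 8
Reactants: 10 ketal enone
Product: 11 3,4-epoxide of 10, oxirane oxygen syn to 4a-H and 9a-H
Conditions: 30% H2O2, aq NaOH, MeOH, 0 °C → rt
Reagents that add atoms: hydrogen peroxide OO
Why: Weitz–Scheffer epoxidation in which hydroperoxide adds to C4 anti to the pseudoaxial C4a–C5 bond, i.e. on the convex face of the cis-fused bicycle, so the oxirane ends syn to the ring-fusion hydrogens.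

Step 9
Reactants: 12 (R)-4-benzyloxazolidin-2-one
Product: 13 (R)-4-benzyl-3-(bromoacetyl)oxazolidin-2-one
Conditions: n-BuLi, THF, −78 °C; BrCH2COBr
Reagents that add atoms: bromoacetyl bromide BrCC(=O)Br
Why: N-Acylation of the lithiated oxazolidinone by the acid bromide, which is far more reactive than the alkyl bromide end.

Step 10
Reactants: 13 (R)-4-benzyl-3-(bromoacetyl)oxazolidin-2-one
Product: 14 diethyl {2-[(R)-4-benzyl-2-oxooxazolidin-3-yl]-2-oxoethyl}phosphonate
Conditions: P(OEt)3, neat, 90 °C
Reagents that add atoms: triethyl phosphite CCOP(OCC)OCC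
Why: Michaelis–Arbuzov reaction of the activated α-bromo imide.

Step 11
Reactants: 11 epoxy ketone
Product: 15 cis-fused 1-formyl-1,4,4-trimethyl-8,8-(ethane-1,2-diyldioxy)octahydroazulen-2(1H)-one, formyl group syn to 3a-H and 8a-H
Conditions: BF3·OEt2 (1.5 equiv), benzene, 0 °C → rt, 20 min; cold water wash; crude used at once
Reagents that add atoms: none
Why: BF3 coordinates the oxirane oxygen, the C4–O bond ionises at the tertiary methyl-bearing carbon, and the ring acyl carbon C2 shifts from C3 to C4 anti to the departing oxygen, so the C2–C4 bond forms, C3 is expelled as the formyl group and the cyclohexanone contracts to a cyclopentanone. The closest known reaction is the BF3-induced rearrangement of β-alkyl α,β-epoxy cyclohexanones such as isophorone oxide to 2-formylcyclopentanones. The five-membered ring closes by this 1,2-shift (ring contraction), not by a cyclisation to which Baldwin's rules apply. The new quaternary centre is fixed by the oxirane configuration, since migration with inversion at C4 places the formyl group on the face of the ring-fusion hydrogens and the methyl group on the other. Acyl shift has to beat hydride shift from C3 (1,2-dione) and from C4a; the electron-withdrawing ketal carbon next to C4a–H and the high migratory aptitude of the acyl group in this concerted process favour it, and a dioxolane oxygen could only participate through a four-membered ring. The β-keto aldehyde is kept away from base and olefinated immediately to prevent deformylation.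

Step 12
Reactants: 15 keto aldehyde; 14 imide phosphonate
Product: 16 (R)-4-benzyl-3-{(E)-3-[1,4,4-trimethyl-2-oxo-8,8-(ethane-1,2-diyldioxy)decahydroazulen-1-yl]prop-2-enoyl}oxazolidin-2-one
Conditions: LiCl, iPr2NEt, MeCN, rt
Reagents that add atoms: none
Why: Horner–Wadsworth–Emmons olefination under mild amine/LiCl conditions reacts only at the aldehyde, consumes the deformylation-prone β-keto aldehyde at once and gives the E-enoyl imide.

Step 13
Reactants: 16 E-enoyl imide
Product: 17 (R)-4-benzyl-3-{3-[1,4,4-trimethyl-2-oxo-8,8-(ethane-1,2-diyldioxy)decahydroazulen-1-yl]pent-4-enoyl}oxazolidin-2-one (C3 of the pentenoyl chain is C1′, configured as in the target)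
Conditions: CH2=CHMgBr, CuBr·SMe2 (1:1), THF–Me2S, −78 → −30 °C; aq NH4Cl
Reagents that add atoms: vinylmagnesium bromide C=C[Mg]Br
Why: Organocopper 1,4-addition to the magnesium-chelated s-cis enoyl imide occurs anti to the benzyl group of the auxiliary, which sets C1′, and the vinylcopper reagent leaves the hindered cyclopentanone alone.

Step 14
Reactants: 17 keto imide
Product: 18 C2 p-toluenesulfonylhydrazone of 17 (C=N geometry not defined)
Conditions: TsNHNH2, THF, 4 Å MS, 55 °C
Reagents that add atoms: p-toluenesulfonohydrazide Cc1ccc(cc1)S(=O)(=O)NN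
Why: Condensation of the cyclopentanone with the sulfonyl hydrazide under near-neutral conditions, to which the β-branched imide and the dioxolane should be inert.

Step 15
Reactants: 18 tosylhydrazone
Product: 19 (R)-4-benzyl-3-{3-[1,4,4-trimethyl-8,8-(ethane-1,2-diyldioxy)decahydroazulen-1-yl]pent-4-enoyl}oxazolidin-2-one (C2 now CH2)
Conditions: catecholborane, CHCl3, 0 °C; then NaOAc·3H2O, reflux
Reagents that add atoms: none
Why: Hydride addition to the C=N bond, acetate-induced loss of sulfinate and extrusion of N2 from the diazene give the methylene group (tosylhydrazone deoxygenation) under conditions that spare imide, ketal and vinyl group.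

Step 16
Reactants: 19 imide
Product: 20 tert-butyl 3-[(R)-4-benzyl-2-oxooxazolidine-3-carbonyl]-4-[1,4,4-trimethyl-8,8-(ethane-1,2-diyldioxy)decahydroazulen-1-yl]hex-5-enoate (C3 is C2′, C4 is C1′)
Conditions: NaHMDS, THF, −78 °C; BrCH2CO2t-Bu, −78 → −40 °C
Reagents that add atoms: tert-butyl bromoacetate CC(C)(C)OC(=O)CBr
Why: Alkylation of the chelated sodium Z-enolate of the imide from the face opposite the benzyl group sets C2′ (auxiliary-controlled enolate alkylation with a reactive α-halo ester).

Step 17
Reactants: 20 alkylated imide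
Product: 22 4-{1-[1,4,4-trimethyl-8,8-(ethane-1,2-diyldioxy)decahydroazulen-1-yl]prop-2-en-1-yl}oxolan-2-one, via hydroxy tert-butyl ester 21 (not isolated)
Conditions: LiBH4, MeOH (1 equiv), Et2O–THF, 0 °C; then CSA (cat.), toluene, 60 °C on the crude
Reagents that add atoms: none
Why: Borohydride reduces the activated exocyclic imide carbonyl but not the tert-butyl ester, and anhydrous acid then closes the γ-lactone with loss of tert-butanol while the dioxolane stays in place.

Step 18
Reactants: 22 vinyl lactone
Product: 24 4-{2-hydroxy-1-[1,4,4-trimethyl-8,8-(ethane-1,2-diyldioxy)decahydroazulen-1-yl]ethyl}oxolan-2-one, via aldehyde 23 (not isolated)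
Conditions: O3, CH2Cl2–MeOH, −78 °C; Me2S; then NaBH4, 0 °C
Reagents that add atoms: ozone [O-][O+]=O
Why: Ozonolysis of the only C=C bond and immediate borohydride reduction of the aldehyde at low temperature give the primary alcohol without epimerisation at C1′, and a γ-lactone tolerates brief NaBH4 exposure.

Step 19
Reactants: 24 hydroxy lactone
Product: 25 2-(5-oxooxolan-3-yl)-2-[1,4,4-trimethyl-8,8-(ethane-1,2-diyldioxy)decahydroazulen-1-yl]ethyl acetate
Conditions: Ac2O, pyridine, DMAP (cat.), CH2Cl2, rt
Reagents that add atoms: acetic anhydride CC(=O)OC(C)=O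
Why: DMAP-catalysed acetylation of the primary alcohol, which also removes any chance of translactonisation.

Step 20
Reactants: 25 ketal acetate
Product: 26 2-(5-oxooxolan-3-yl)-2-(1,4,4-trimethyl-8-oxodecahydroazulen-1-yl)ethyl acetate
Conditions: PPTS, acetone–H2O, 55 °C
Reagents that add atoms: water O
Why: Mild aqueous acid hydrolyses the dioxolane, acetate and lactone are stable to it, and the short exposure limits epimerisation at C8a.

Step 21
Reactants: 26 ketone
Product: 27 (2R)-2-[(3R)-5-oxooxolan-3-yl]-2-[(1R,3aR,8aS)-1,4,4-trimethyl-8-methylidenedecahydroazulen-1-yl]ethyl acetate (target)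
Conditions: Zn, CH2Br2, TiCl4, THF–CH2Cl2, 0 °C → rt
Reagents that add atoms: dibromomethane BrCBr
Why: Takai–Lombardo methylenation, whose non-basic gem-dizinc reagent converts the hindered, enolisable ketone into the exocyclic alkene without epimerising C8a and leaves acetate and lactone untouched.

**Compound list**

1 | 3-methylcyclohex-2-en-1-one | CC1=CC(=O)CCC1 | starting material
2 | 3,3-dimethyl-1-(trimethylsilyloxy)cyclohex-1-ene | C[Si](C)(C)OC1=CC(C)(C)CCC1 | intermediate
3 | (±)-5,5-dimethyl-1-(trimethylsilyloxy)bicyclo[4.1.0]heptane (racemic) | C[Si](C)(C)OC12CCCC(C)(C)C1C2 | intermediate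
4 | (±)-3-chloro-4,4-dimethylcycloheptan-1-one (racemic, not isolated) | O=C1CC(Cl)C(C)(C)CCC1 | intermediate
5 | 4,4-dimethylcyclohept-2-en-1-one | O=C1C=CC(C)(C)CCC1 | intermediate
6 | (E)-pent-3-en-2-one | C/C=C/C(C)=O | starting material
7 | (E)-2-(triisopropylsilyloxy)penta-1,3-diene | C=C(O[Si](C(C)C)(C(C)C)C(C)C)/C=C/C | intermediate
8 | cis-fused 4,9,9-trimethyl-2-(triisopropylsilyloxy)-1,4,4a,6,7,8,9,9a-octahydro-5H-benzo[7]annulen-5-one, 4-H/4a-H/9a-H all cis | O=C1CCCC(C)(C)[C@@H]2CC(O[Si](C(C)C)(C(C)C)C(C)C)=C[C@H](C)[C@H]12 | intermediate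
9 | cis-4,9,9-trimethyl-4a,6,7,8,9,9a-hexahydro-1H-benzo[7]annulene-2,5-dione | O=C1CCCC(C)(C)[C@@H]2CC(=O)C=C(C)[C@H]12 | intermediate
10 | cis-5,5-(ethane-1,2-diyldioxy)-4,9,9-trimethyl-1,4a,5,6,7,8,9,9a-octahydro-2H-benzo[7]annulen-2-one | C12(OCCO1)CCCC(C)(C)[C@@H]3CC(=O)C=C(C)[C@H]23 | intermediate
11 | 3,4-epoxide of 10, oxirane oxygen syn to 4a-H/9a-H (key-step precursor) | C12(OCCO1)CCCC(C)(C)[C@@H]3CC(=O)[C@H]4O[C@@]4(C)[C@H]23 | intermediate
12 | (R)-4-benzyloxazolidin-2-one | O=C1N[C@H](Cc2ccccc2)CO1 | starting material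
13 | (R)-4-benzyl-3-(bromoacetyl)oxazolidin-2-one | O=C1OC[C@@H](Cc2ccccc2)N1C(=O)CBr | intermediate
14 | diethyl {2-[(R)-4-benzyl-2-oxooxazolidin-3-yl]-2-oxoethyl}phosphonate | CCOP(=O)(OCC)CC(=O)N1[C@H](Cc2ccccc2)COC1=O | intermediate
15 | cis-fused 1-formyl-1,4,4-trimethyl-8,8-(ethane-1,2-diyldioxy)octahydroazulen-2(1H)-one, CHO syn to 3a-H/8a-H (key-step product) | C12(OCCO1)CCCC(C)(C)[C@@H]3CC(=O)[C@@](C)(C=O)[C@H]23 | intermediate
16 | E-enoyl imide: 15 with CHO converted into (E)-CH=CH–C(=O)–N of (R)-4-benzyloxazolidin-2-one | C12(OCCO1)CCCC(C)(C)[C@@H]3CC(=O)[C@@](C)(/C=C/C(=O)N4[C@H](Cc5ccccc5)COC4=O)[C@H]23 | intermediate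
17 | vinyl adduct: C1′ bears vinyl and CH2C(=O)N-oxazolidinone, C2 ketone present | C12(OCCO1)CCCC(C)(C)[C@@H]3CC(=O)[C@@](C)([C@H](C=C)CC(=O)N4[C@H](Cc5ccccc5)COC4=O)[C@H]23 | intermediate
18 | C2 tosylhydrazone of 17 (C=N geometry undefined) | C12(OCCO1)CCCC(C)(C)[C@@H]3CC(=NNS(=O)(=O)c6ccc(C)cc6)[C@@](C)([C@H](C=C)CC(=O)N4[C@H](Cc5ccccc5)COC4=O)[C@H]23 | intermediate
19 | 2-deoxo analogue of 17 (C2 = CH2) | C12(OCCO1)CCCC(C)(C)[C@@H]3CC[C@@](C)([C@H](C=C)CC(=O)N4[C@H](Cc5ccccc5)COC4=O)[C@H]23 | intermediate
20 | 19 alkylated at C2′ with CH2CO2t-Bu | C12(OCCO1)CCCC(C)(C)[C@@H]3CC[C@@](C)([C@H](C=C)[C@@H](CC(=O)OC(C)(C)C)C(=O)N4[C@H](Cc5ccccc5)COC4=O)[C@H]23 | intermediate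
21 | tert-butyl 3-(hydroxymethyl)-4-(ring C1)hex-5-enoate (not isolated) | C12(OCCO1)CCCC(C)(C)[C@@H]3CC[C@@](C)([C@H](C=C)[C@@H](CC(=O)OC(C)(C)C)CO)[C@H]23 | intermediate
22 | γ-lactone with vinyl group on C1′, ketal at C8 | C12(OCCO1)CCCC(C)(C)[C@@H]3CC[C@@](C)([C@H](C=C)[C@@H]4COC(=O)C4)[C@H]23 | intermediate
23 | C1′ aldehyde from ozonolysis of 22 (not isolated) | C12(OCCO1)CCCC(C)(C)[C@@H]3CC[C@@](C)([C@H](C=O)[C@@H]4COC(=O)C4)[C@H]23 | intermediate
24 | primary alcohol (CH2OH on C1′), ketal lactone | C12(OCCO1)CCCC(C)(C)[C@@H]3CC[C@@](C)([C@H](CO)[C@@H]4COC(=O)C4)[C@H]23 | intermediate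
25 | acetate of 24 | C12(OCCO1)CCCC(C)(C)[C@@H]3CC[C@@](C)([C@H](COC(C)=O)[C@@H]4COC(=O)C4)[C@H]23 | intermediate
26 | C8 ketone (cis-fused hydroazulen-8-one) with complete side chain | O=C1CCCC(C)(C)[C@@H]2CC[C@@](C)([C@H](COC(C)=O)[C@@H]3COC(=O)C3)[C@H]12 | intermediate
27 | (2R)-2-[(3R)-5-oxooxolan-3-yl]-2-[(1R,3aR,8aS)-1,4,4-trimethyl-8-methylidenedecahydroazulen-1-yl]ethyl acetate | C=C1CCCC(C)(C)[C@@H]2CC[C@@](C)([C@H](COC(C)=O)[C@@H]3COC(=O)C3)[C@H]12 | target

**Step count and risks**

Total: 21 steps. Longest linear sequence: 18 steps (1 → 27 through steps 1–3, 5–8, 11–21). The diene (step 4) and the phosphonate (steps 9–10) are side branches.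

Steps most likely to fail:

1. Step 5. The γ,γ-disubstituted enone may react too slowly with the chiral catalyst, or the catalyst may discriminate the enone faces poorly. Fallback: give up catalyst control and resolve through the auxiliary that the route installs anyway. Setting out from 5 (with 7), an achiral Lewis acid (EtAlCl2, toluene, −20 °C) or simple heating should give the racemic cis adduct, that is 8 together with its mirror image ent-8 F1. Steps 6, 7, 8 and 11 are then run on the racemate, which carries ent-9 F2, ent-10 F3, ent-11 F4 and ent-15 F5 alongside 9, 10, 11 and 15. Olefination with enantiopure 14 as in step 12 turns the two enantiomers into 16 and the diastereomeric enoyl imide F6, which should be separable by chromatography or crystallisation. The fallback returns to the route at 16.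

2. Step 13. Transfer of the vinyl group to the neopentyl-type β-carbon may be slow, 1,2-attack or reduction may compete, and the auxiliary may be mismatched with the C1 centre. Fallback: form the C1′–C bond intramolecularly by a [3,3] shift and attach the auxiliary afterwards. Setting out from 15, Wittig reaction with ethyl (triphenylphosphoranylidene)acetate gives the E-keto enoate F7. The C2 ketone is removed as in steps 14–15, through the tosylhydrazone F8 to the deoxygenated enoate F9. DIBAL-H reduction gives the allylic alcohol F10. Johnson–Claisen rearrangement (triethyl orthoacetate, cat. propionic acid, 140 °C) places CH2CO2Et on C1′ and turns the former chain into the vinyl group, giving the ester F11. Saponification gives the acid F12, which is coupled with 12 (pivaloyl chloride, Et3N, LiCl) to return to the route at 19. Here C1′ depends on the chair transition state and the bias of the quaternary centre instead of the auxiliary, so any C1′ epimer would be separated at the imide stage.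

3. Step 11. Hydride shift to the 1,2-dione, opening of the dioxolane by BF3, or loss of the formyl group during handling may erode the acyl shift. Fallback: run the same 1,2-shift at the alcohol oxidation level, where the product cannot deformylate. Setting out from 11, Luche reduction gives the epoxy alcohol F13 (either C2 epimer serves). Silylation (TBSOTf, 2,6-lutidine) gives the epoxy silyl ether F14. A bulky aluminium aryloxide (methylaluminium bis(4-bromo-2,6-di-tert-butylphenoxide), CH2Cl2, −78 °C) triggers the known epoxy silyl ether to β-siloxy aldehyde rearrangement, with migration of the carbinol carbon anti to the oxirane oxygen, and gives the ring-contracted siloxy aldehyde F15. Olefination with 14 as in step 12 gives the siloxy enoyl imide F16, HF·pyridine gives the hydroxy enoyl imide F17, and Dess–Martin oxidation returns to the route at 16.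

Further compounds
F1 | step 5 | ent-8 (mirror image of 8, formed with 8 as the racemate) | O=C1CCCC(C)(C)[C@H]2CC(O[Si](C(C)C)(C(C)C)C(C)C)=C[C@@H](C)[C@@H]12
F2 | step 5 | ent-9 | O=C1CCCC(C)(C)[C@H]2CC(=O)C=C(C)[C@@H]12
F3 | step 5 | ent-10 | C12(OCCO1)CCCC(C)(C)[C@H]3CC(=O)C=C(C)[C@@H]23
F4 | step 5 | ent-11 | C12(OCCO1)CCCC(C)(C)[C@H]3CC(=O)[C@@H]4O[C@]4(C)[C@@H]23
F5 | step 5 | ent-15 | C12(OCCO1)CCCC(C)(C)[C@H]3CC(=O)[C@](C)(C=O)[C@@H]23
F6 | step 5 | diastereomer of 16 (mirror-image bicyclic core, (R)-auxiliary) | C12(OCCO1)CCCC(C)(C)[C@H]3CC(=O)[C@](C)(/C=C/C(=O)N4[C@H](Cc5ccccc5)COC4=O)[C@@H]23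
F7 | step 13 | ethyl (E)-3-[1,4,4-trimethyl-2-oxo-8,8-(ethane-1,2-diyldioxy)decahydroazulen-1-yl]prop-2-enoate | C12(OCCO1)CCCC(C)(C)[C@@H]3CC(=O)[C@@](C)(/C=C/C(=O)OCC)[C@H]23
F8 | step 13 | C2 tosylhydrazone of F7 | C12(OCCO1)CCCC(C)(C)[C@@H]3CC(=NNS(=O)(=O)c4ccc(C)cc4)[C@@](C)(/C=C/C(=O)OCC)[C@H]23
F9 | step 13 | 2-deoxo enoate (C2 = CH2) | C12(OCCO1)CCCC(C)(C)[C@@H]3CC[C@@](C)(/C=C/C(=O)OCC)[C@H]23
F10 | step 13 | (E)-allylic alcohol from F9 | C12(OCCO1)CCCC(C)(C)[C@@H]3CC[C@@](C)(/C=C/CO)[C@H]23
F11 | step 13 | ethyl 3-(ring C1)pent-4-enoate (Johnson–Claisen product) | C12(OCCO1)CCCC(C)(C)[C@@H]3CC[C@@](C)([C@H](C=C)CC(=O)OCC)[C@H]23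
F12 | step 13 | 3-(ring C1)pent-4-enoic acid | C12(OCCO1)CCCC(C)(C)[C@@H]3CC[C@@](C)([C@H](C=C)CC(=O)O)[C@H]23
F13 | step 11 | epoxy alcohol from 11 (C2 carbinol, epimer not defined) | C12(OCCO1)CCCC(C)(C)[C@@H]3CC(O)[C@H]4O[C@@]4(C)[C@H]23
F14 | step 11 | tert-butyldimethylsilyl ether of F13 | C12(OCCO1)CCCC(C)(C)[C@@H]3CC(O[Si](C)(C)C(C)(C)C)[C@H]4O[C@@]4(C)[C@H]23
F15 | step 11 | ring-contracted 2-(tert-butyldimethylsilyloxy)-1-formyl-1-methyl hydroazulene (β-siloxy aldehyde) | C12(OCCO1)CCCC(C)(C)[C@@H]3CC(O[Si](C)(C)C(C)(C)C)[C@@](C)(C=O)[C@H]23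
F16 | step 11 | E-enoyl imide from F15 (C2 silyl ether analogue of 16) | C12(OCCO1)CCCC(C)(C)[C@@H]3CC(O[Si](C)(C)C(C)(C)C)[C@@](C)(/C=C/C(=O)N4[C@H](Cc5ccccc5)COC4=O)[C@H]23
F17 | step 11 | C2 alcohol analogue of 16 | C12(OCCO1)CCCC(C)(C)[C@@H]3CC(O)[C@@](C)(/C=C/C(=O)N4[C@H](Cc5ccccc5)COC4=O)[C@H]23
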